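**Plan**

1. Ring atoms are numbered O1, C2 (CH3), C3 (CHO), C4 (CH2CO2R), C5 (CO2Me), C6. Retrosynthesis: the benzyl ethers and the CHO (from CH2OTr) are adjusted last; the dihydropyran is cut at C4–C5 and O1–C6 to a δ-hydroxy (E)-enoate and methyl propiolate; the enoate C=C is cut by cross-metathesis to a hydroxytyrosol acrylate and a 2-vinyl-1,3-diol; the C2–C3 bond is cut by an aldol reaction.
2. Enabling feature: O1–C6H=C5(CO2Me) is a vinylogous carbonate, the adduct of an alkoxide with methyl propiolate, and C4 lies β to the carbonyl of the CH2CO2R arm. The C5 carbanion created by the O-addition therefore finds C4 as the β-carbon of a tethered enoate and closes the six-membered ring there.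
3. Forward: Evans aldol (C2–C3), reduction and tritylation, cross-metathesis (enoate), oxa-Michael/Michael annulation (O1–C6, then ring closure C5–C4), then detritylation, oxidation and debenzylation.
4. Stereochemistry: C2 and C3 come from the auxiliary-controlled syn-aldol reaction; C4 is set in the ring closure by the adjacent C3 centre (all substituents pseudo-equatorial); the epimerisable formyl-bearing C3 ends in the trans,trans arrangement, which is also the more stable one.

Key step: step 8

**Step 1**
Reactants: 1 (R)-4-benzyl-1,3-oxazolidin-2-one; 2 (E)-but-2-enoyl chloride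
Product: 3 (R)-4-benzyl-3-[(E)-but-2-enoyl]-1,3-oxazolidin-2-one
Conditions: n-BuLi, THF, −78 °C; then 2, −78 → 0 °C
Reagents that add atoms: none
Why: N-acylation of the lithiated oxazolidinone by the acid chloride is the standard entry to Evans imides and forms no stereocentre.

**Step 2**
Reactants: 3 (R)-4-benzyl-3-[(E)-but-2-enoyl]-1,3-oxazolidin-2-one; 4 acetaldehyde
Product: 6 (4R)-4-benzyl-3-[(2R,3S)-2-ethenyl-3-hydroxybutanoyl]-1,3-oxazolidin-2-one, via boron dienolate 5 (not isolated)
Conditions: Bu2BOTf, Et3N, CH2Cl2, −78 → 0 °C; 4, −78 → 0 °C; pH 7 buffer, MeOH, H2O2, 0 °C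
Reagents that add atoms: none
Why: Evans syn-aldol reaction, in which the dibutylboron (Z)-dienolate reacts at its α-carbon through a Zimmerman–Traxler chair on the face away from the benzyl group, so that the carbinol centre (S) and the vinyl-bearing centre (R) are set syn, the relationship that becomes the trans C2/C3 pair of the ring.

**Step 3**
Reactants: 6 (4R)-4-benzyl-3-[(2R,3S)-2-ethenyl-3-hydroxybutanoyl]-1,3-oxazolidin-2-one
Product: 7 (2S,3S)-2-ethenylbutane-1,3-diol
Conditions: LiBH4, THF, 0 °C → rt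
Reagents that add atoms: none
Why: Reductive cleavage of the imide by LiBH4 should give the 1,3-diol without touching the alkene or either stereocentre and returns the auxiliary (the descriptor of the vinyl-bearing carbon changes to S only through the CIP priorities).

**Step 4**
Reactants: 7 (2S,3S)-2-ethenylbutane-1,3-diol
Product: 8 (2S,3S)-3-[(triphenylmethoxy)methyl]pent-4-en-2-ol
Conditions: TrCl, Et3N, DMAP (cat.), CH2Cl2, rt
Reagents that add atoms: trityl chloride, ClC(c1ccccc1)(c1ccccc1)c1ccccc1
Why: Tritylation is selective for the primary hydroxyl on steric grounds and gives an ether that, unlike a silyl ether, cannot shift to the neighbouring alkoxide in step 8.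

**Step 5**
Reactants: 9 hydroxytyrosol, 4-(2-hydroxyethyl)benzene-1,2-diol
Product: 10 2-[3,4-bis(benzyloxy)phenyl]ethanol
Conditions: BnBr, K2CO3, acetone, reflux
Reagents that add atoms: benzyl bromide, BrCc1ccccc1
Why: Williamson ether synthesis in which K2CO3 deprotonates only the two phenols, so the primary alcohol should stay free.

**Step 6**
Reactants: 10 2-[3,4-bis(benzyloxy)phenyl]ethanol; 11 acryloyl chloride
Product: 12 2-[3,4-bis(benzyloxy)phenyl]ethyl prop-2-enoate
Conditions: Et3N, CH2Cl2, 0 °C
Reagents that add atoms: none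
Why: O-acylation of the primary alcohol by the acid chloride in the presence of an amine base is a routine esterification.

**Step 7**
Reactants: 8 (2S,3S)-3-[(triphenylmethoxy)methyl]pent-4-en-2-ol; 12 2-[3,4-bis(benzyloxy)phenyl]ethyl prop-2-enoate
Product: 13 2-[3,4-bis(benzyloxy)phenyl]ethyl (2E,4S,5S)-5-hydroxy-4-[(triphenylmethoxy)methyl]hex-2-enoate
Conditions: RuCl2(H2IMes)(=CH-C6H4-2-O-i-Pr) (second-generation Hoveyda–Grubbs catalyst, H2IMes = 1,3-dimesitylimidazolidin-2-ylidene, 5 mol %), excess 12, CH2Cl2, 40 °C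
Reagents that add atoms: none
Why: Olefin cross-metathesis of a terminal alkene with an acrylate is reliably (E)-selective and should leave the free secondary alcohol and both stereocentres untouched.

**Step 8**
Reactants: 13 2-[3,4-bis(benzyloxy)phenyl]ethyl (2E,4S,5S)-5-hydroxy-4-[(triphenylmethoxy)methyl]hex-2-enoate; 14 methyl propiolate
Product: 18 methyl (2S,3S,4R)-4-(2-{2-[3,4-bis(benzyloxy)phenyl]ethoxy}-2-oxoethyl)-2-methyl-3-[(triphenylmethoxy)methyl]-3,4-dihydro-2H-pyran-5-carboxylate, via potassium alkoxide 15 (not isolated), via potassium allenolate 16 (not isolated), via potassium ester enolate 17 (not isolated)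
Conditions: KH (1.0 equiv), THF, 0 °C; then 14 (1.05 equiv, slow addition, high dilution), −78 → −40 °C; AcOH, −78 °C
Reagents that add atoms: none
Why: Proposed new method: alkoxide 15 adds to the β-carbon of methyl propiolate (oxa-Michael), and the allenolate 16 so formed, whose carbanionic carbon is the future C5, attacks C4, the β-carbon of the tethered (E)-enoate, before it is protonated; this gives ester enolate 17 and, after the acetic acid quench, dihydropyran 18. The closest known reaction type is the base- or amine-promoted oxa-Michael/Michael annulation of 2-hydroxychalcones and 2-hydroxycinnamates with propiolates and ynones to 4H-chromenes, together with the nucleophile-initiated Michael/aldol couplings of propiolates; here an aliphatic δ-hydroxy enoate takes the place of the phenol. The ring closes in a 6-exo-trig (enolendo) Michael addition, and the endocyclic C5=C6 bond can form because an allenolate has no fixed geometry at C5. The new stereocentre C4 is controlled by the adjacent C3 centre: in the half-chair transition state the C2 methyl, the C3 trityloxymethyl group and the exocyclic enoate carbon are all pseudo-equatorial, with C3–H eclipsing the enoate double bond, which should place the CH2CO2R arm trans to the C3 substituent. The step needs ring closure to outrun protonation of 16; the preformed alcohol-free alkoxide, the slow addition of 14 at low temperature and the non-migrating trityl ether are chosen for this, and closure of the alkoxide onto its own enoate would be a disfavoured 4-exo process.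

**Step 9**
Reactants: 18 methyl (2S,3S,4R)-4-(2-{2-[3,4-bis(benzyloxy)phenyl]ethoxy}-2-oxoethyl)-2-methyl-3-[(triphenylmethoxy)methyl]-3,4-dihydro-2H-pyran-5-carboxylate
Product: 19 methyl (2S,3S,4R)-4-(2-{2-[3,4-bis(benzyloxy)phenyl]ethoxy}-2-oxoethyl)-3-(hydroxymethyl)-2-methyl-3,4-dihydro-2H-pyran-5-carboxylate
Conditions: CF3CO2H (3 vol %), Et3SiH, CH2Cl2, 0 °C, short reaction time
Reagents that add atoms: none
Why: Acidolysis of the trityl ether with the trityl cation trapped irreversibly as triphenylmethane (ionic hydrogenation) should be too mild and too brief to affect the benzyl ethers, the esters or the vinylogous carbonate.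

**Step 10**
Reactants: 19 methyl (2S,3S,4R)-4-(2-{2-[3,4-bis(benzyloxy)phenyl]ethoxy}-2-oxoethyl)-3-(hydroxymethyl)-2-methyl-3,4-dihydro-2H-pyran-5-carboxylate
Product: 20 methyl (2S,3R,4R)-4-(2-{2-[3,4-bis(benzyloxy)phenyl]ethoxy}-2-oxoethyl)-3-formyl-2-methyl-3,4-dihydro-2H-pyran-5-carboxylate
Conditions: Dess–Martin periodinane, CH2Cl2, 0 °C → rt
Reagents that add atoms: none
Why: Dess–Martin oxidation under near-neutral conditions should give the aldehyde with C3 unchanged in space (its descriptor becomes R only through the CIP priorities), and this trans,trans arrangement is also the one favoured should any enolisation occur.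

**Step 11**
Reactants: 20 methyl (2S,3R,4R)-4-(2-{2-[3,4-bis(benzyloxy)phenyl]ethoxy}-2-oxoethyl)-3-formyl-2-methyl-3,4-dihydro-2H-pyran-5-carboxylate
Product: 21 methyl (2S,3R,4R)-4-{2-[2-(3,4-dihydroxyphenyl)ethoxy]-2-oxoethyl}-3-formyl-2-methyl-3,4-dihydro-2H-pyran-5-carboxylate (CNP0172886.1)
Conditions: H2 (1 atm), Pd/C, EtOAc, rt
Reagents that add atoms: none
Why: Hydrogenolysis of the two aryl benzyl ethers over Pd/C at 1 atm should be fast relative to reduction of the hindered push–pull ring alkene or of the aldehyde and frees the catechol under neutral conditions.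

**Compound list**

1 | (R)-4-benzyl-1,3-oxazolidin-2-one | O=C1N[C@H](Cc2ccccc2)CO1 | starting material
2 | (E)-but-2-enoyl chloride | C/C=C/C(Cl)=O | starting material
3 | (R)-4-benzyl-3-[(E)-but-2-enoyl]-1,3-oxazolidin-2-one | C/C=C/C(=O)N1[C@H](Cc2ccccc2)COC1=O | intermediate
4 | acetaldehyde | CC=O | starting material
5 | dibutylboron (Z)-dienolate of 3 (not isolated) | C=C/C=C(\OB(CCCC)CCCC)N1[C@H](Cc2ccccc2)COC1=O | intermediate
6 | (4R)-4-benzyl-3-[(2R,3S)-2-ethenyl-3-hydroxybutanoyl]-1,3-oxazolidin-2-one | O[C@@H](C)[C@H](C(=O)N1[C@H](Cc2ccccc2)COC1=O)C=C | intermediate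
7 | (2S,3S)-2-ethenylbutane-1,3-diol | O[C@@H](C)[C@H](CO)C=C | intermediate
8 | (2S,3S)-3-[(triphenylmethoxy)methyl]pent-4-en-2-ol | O[C@@H](C)[C@H](COC(c1ccccc1)(c1ccccc1)c1ccccc1)C=C | intermediate
9 | hydroxytyrosol, 4-(2-hydroxyethyl)benzene-1,2-diol | OCCc1ccc(O)c(O)c1 | starting material
10 | 2-[3,4-bis(benzyloxy)phenyl]ethanol | OCCc1ccc(OCc2ccccc2)c(OCc2ccccc2)c1 | intermediate
11 | acryloyl chloride | C=CC(Cl)=O | starting material
12 | 2-[3,4-bis(benzyloxy)phenyl]ethyl prop-2-enoate | C=CC(=O)OCCc1ccc(OCc2ccccc2)c(OCc2ccccc2)c1 | intermediate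
13 | 2-[3,4-bis(benzyloxy)phenyl]ethyl (2E,4S,5S)-5-hydroxy-4-[(triphenylmethoxy)methyl]hex-2-enoate | O[C@@H](C)[C@H](COC(c1ccccc1)(c1ccccc1)c1ccccc1)/C=C/C(=O)OCCc1ccc(OCc2ccccc2)c(OCc2ccccc2)c1 | intermediate
14 | methyl propiolate | C#CC(=O)OC | starting material
15 | potassium alkoxide of 13 (not isolated) | [K+].[O-][C@@H](C)[C@H](COC(c1ccccc1)(c1ccccc1)c1ccccc1)/C=C/C(=O)OCCc1ccc(OCc2ccccc2)c(OCc2ccccc2)c1 | intermediate
16 | potassium allenolate from 15 and 14 (not isolated) | [K+].COC([O-])=C=CO[C@@H](C)[C@H](COC(c1ccccc1)(c1ccccc1)c1ccccc1)/C=C/C(=O)OCCc1ccc(OCc2ccccc2)c(OCc2ccccc2)c1 | intermediate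
17 | potassium ester enolate of 18 (not isolated) | [K+].COC(=O)C1=CO[C@@H](C)[C@H](COC(c2ccccc2)(c2ccccc2)c2ccccc2)[C@H]1C=C([O-])OCCc1ccc(OCc2ccccc2)c(OCc2ccccc2)c1 | intermediate
18 | methyl (2S,3S,4R)-4-(2-{2-[3,4-bis(benzyloxy)phenyl]ethoxy}-2-oxoethyl)-2-methyl-3-[(triphenylmethoxy)methyl]-3,4-dihydro-2H-pyran-5-carboxylate | COC(=O)C1=CO[C@@H](C)[C@H](COC(c2ccccc2)(c2ccccc2)c2ccccc2)[C@H]1CC(=O)OCCc1ccc(OCc2ccccc2)c(OCc2ccccc2)c1 | intermediate
19 | methyl (2S,3S,4R)-4-(2-{2-[3,4-bis(benzyloxy)phenyl]ethoxy}-2-oxoethyl)-3-(hydroxymethyl)-2-methyl-3,4-dihydro-2H-pyran-5-carboxylate | COC(=O)C1=CO[C@@H](C)[C@H](CO)[C@H]1CC(=O)OCCc1ccc(OCc2ccccc2)c(OCc2ccccc2)c1 | intermediate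
20 | methyl (2S,3R,4R)-4-(2-{2-[3,4-bis(benzyloxy)phenyl]ethoxy}-2-oxoethyl)-3-formyl-2-methyl-3,4-dihydro-2H-pyran-5-carboxylate | COC(=O)C1=CO[C@@H](C)[C@H](C=O)[C@H]1CC(=O)OCCc1ccc(OCc2ccccc2)c(OCc2ccccc2)c1 | intermediate
21 | methyl (2S,3R,4R)-4-{2-[2-(3,4-dihydroxyphenyl)ethoxy]-2-oxoethyl}-3-formyl-2-methyl-3,4-dihydro-2H-pyran-5-carboxylate | COC(=O)C1=CO[C@@H](C)[C@H](C=O)[C@H]1CC(=O)OCCc1ccc(O)c(O)c1 | target

**Step count**

Total steps: 11. Longest linear sequence: 9 steps (steps 1–4 and 7–11); steps 5 and 6 make the acrylate partner.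

**Steps most likely to fail**

Step 8. The allenolate may be protonated before it cyclises, by proton transfer from the acetylenic C–H of the reagent or from alcohol regenerated in that way, which would stop the sequence at the open-chain enol ether. Facial selectivity at C4 may also be incomplete. The fallback uses known chemistry, sets out from 13 and returns at 18. N-Methylmorpholine-catalysed oxa-Michael addition of 13 to 14 (CH2Cl2, rt) should give the open-chain methyl (E)-3-alkoxyacrylate F1, which is also the product expected from premature protonation. Iodination with N-iodosuccinimide and AcOH in CH2Cl2 followed by Et3N should give the methyl (Z)-2-iodo-3-alkoxyacrylate F2. Bu3SnH with AIBN (benzene, 80 °C, slow addition) should then close the same C5–C4 bond by 6-exo-trig cyclisation of the vinyl radical onto the enoate, giving 18.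

Step 7. Cross-metathesis at the branched allylic position may be slow, so that homodimerisation of the acrylate and double-bond migration compete. The fallback replaces metathesis by olefination, sets out from 8 and returns at 13. Ozonolysis of 8 (O3, CH2Cl2, −78 °C; PPh3) should give (2S,3S)-3-hydroxy-2-[(triphenylmethoxy)methyl]butanal F3, used crude. A Horner–Wadsworth–Emmons reaction under Masamune–Roush conditions (LiCl, i-Pr2NEt, MeCN) with 2-[3,4-bis(benzyloxy)phenyl]ethyl 2-(diethoxyphosphoryl)acetate F4, made from 10 and diethylphosphonoacetic acid (DCC, DMAP), should then give the (E)-enoate 13.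

Step 11. Over-reduction at the formyl group may accompany hydrogenolysis. The fallback takes the aldehyde out of play during debenzylation, sets out from 20 and returns at 21. Acetalisation (HC(OMe)3, PPTS, MeOH) should give the dimethyl acetal F5; hydrogenolysis (H2, Pd/C, EtOAc) should give the catechol acetal F6; mild hydrolysis (AcOH, H2O, THF) should then release 21.

**Further compounds**

F1 | step 8 | 2-[3,4-bis(benzyloxy)phenyl]ethyl (2E,4S,5S)-5-{[(E)-3-methoxy-3-oxoprop-1-enyl]oxy}-4-[(triphenylmethoxy)methyl]hex-2-enoate | COC(=O)/C=C/O[C@@H](C)[C@H](COC(c1ccccc1)(c1ccccc1)c1ccccc1)/C=C/C(=O)OCCc1ccc(OCc2ccccc2)c(OCc2ccccc2)c1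
F2 | step 8 | 2-[3,4-bis(benzyloxy)phenyl]ethyl (2E,4S,5S)-5-{[(Z)-2-iodo-3-methoxy-3-oxoprop-1-enyl]oxy}-4-[(triphenylmethoxy)methyl]hex-2-enoate | COC(=O)/C(I)=C/O[C@@H](C)[C@H](COC(c1ccccc1)(c1ccccc1)c1ccccc1)/C=C/C(=O)OCCc1ccc(OCc2ccccc2)c(OCc2ccccc2)c1
F3 | step 7 | (2S,3S)-3-hydroxy-2-[(triphenylmethoxy)methyl]butanal | O[C@@H](C)[C@H](COC(c1ccccc1)(c1ccccc1)c1ccccc1)C=O
F4 | step 7 | 2-[3,4-bis(benzyloxy)phenyl]ethyl 2-(diethoxyphosphoryl)acetate | CCOP(=O)(OCC)CC(=O)OCCc1ccc(OCc2ccccc2)c(OCc2ccccc2)c1
F5 | step 11 | methyl (2S,3R,4R)-4-(2-{2-[3,4-bis(benzyloxy)phenyl]ethoxy}-2-oxoethyl)-3-(dimethoxymethyl)-2-methyl-3,4-dihydro-2H-pyran-5-carboxylate | COC(=O)C1=CO[C@@H](C)[C@H](C(OC)OC)[C@H]1CC(=O)OCCc1ccc(OCc2ccccc2)c(OCc2ccccc2)c1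
F6 | step 11 | methyl (2S,3R,4R)-4-{2-[2-(3,4-dihydroxyphenyl)ethoxy]-2-oxoethyl}-3-(dimethoxymethyl)-2-methyl-3,4-dihydro-2H-pyran-5-carboxylate | COC(=O)C1=CO[C@@H](C)[C@H](C(OC)OC)[C@H]1CC(=O)OCCc1ccc(O)c(O)c1
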